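**Retrosynthetic overview**

1. The C15 hydrogen malonate (alcoholysis of Meldrum's acid) and the C18 angelate (mixed-anhydride acylation with angelic acid) are removed first; C13 is traced to a BINAP-ruthenium hydrogenation of a 13E allylic alcohol.
2. The strategy rests on the trans-fused ring A/ring B decalin with its five contiguous centers C4 (equatorial C18-O, axial C19), C5, C10, C9 and C8 (equatorial OH, axial C17), which is the chair-chair fold of an all-E C20 tetraene in the ent sense.
3. Key disconnection: C4-C5, C9-C10 and C8-OH, all formed in one enzymatic, protonation-initiated bicyclisation ended by water; ring A closes first and ring B second within the same cascade.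
4. The acyclic diphosphate comes from geranylgeraniol by oxidation of the terminal E-methyl group (the future C18) and chloride-to-diphosphate exchange at C1.

Key step: step 8

Remark: acyclic compounds carry geranylgeraniol numbering (C1 = CH2O, C16 = terminal E carbon) and bicyclic ones labdane numbering; diphosphates are drawn as free acids although handled as ammonium or tetrabutylammonium salts; the base-deleted class 2 diterpene cyclase is taken to be available by heterologous expression.

**Route**

Step 1
Reactants: 1 geranylgeraniol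
Product: 2 geranylgeranyl acetate
Conditions: Ac2O, pyridine, DMAP (cat.), CH2Cl2, 0 °C to rt
Reagents that add atoms: acetic anhydride CC(=O)OC(C)=O
Why: DMAP-catalysed acyl transfer masks O1 and makes the C2-C3 alkene electron-poor, so that the following ene oxidation avoids it.

Step 2
Reactants: 2 geranylgeranyl acetate
Product: 3 (2E,6E,10E,14E)-16-hydroxygeranylgeranyl acetate
Conditions: SeO2 (0.1 equiv), salicylic acid (0.1 equiv), t-BuOOH (70% aq., 3 equiv), CH2Cl2, 0 °C to rt; stopped at partial conversion and 2 recycled
Reagents that add atoms: selenium dioxide O=[Se]=O (catalytic oxygen carrier); tert-butyl hydroperoxide CC(C)(C)OO (net oxygen source)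
Why: The Sharpless SeO2/t-BuOOH allylic oxidation (ene reaction, then [2,3]-sigmatropic shift) should attack the most electron-rich and least hindered terminal alkene and deliver oxygen to the methyl group trans to the chain, giving the E-hydroxymethyl isomer.

Step 3
Reactants: 3 (2E,6E,10E,14E)-16-hydroxygeranylgeranyl acetate
Product: 4 (2E,6E,10E,14E)-16-(tert-butyldimethylsilyloxy)geranylgeranyl acetate
Conditions: TBSCl, imidazole, DMF, 0 °C to rt
Reagents that add atoms: tert-butyldimethylsilyl chloride CC(C)(C)[Si](C)(C)Cl
Why: Imidazole-promoted silylation of the primary allylic hydroxyl gives an ether that survives methanolysis, chlorination and diphosphate displacement.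

Step 4
Reactants: 4 (2E,6E,10E,14E)-16-(tert-butyldimethylsilyloxy)geranylgeranyl acetate
Product: 5 (2E,6E,10E,14E)-16-(tert-butyldimethylsilyloxy)geranylgeraniol
Conditions: K2CO3 (0.2 equiv), MeOH, 0 °C to rt
Reagents that add atoms: none
Why: Base-catalysed transesterification removes the acetate and leaves the silyl ether and the four E alkenes untouched.

Step 5
Reactants: 5 (2E,6E,10E,14E)-16-(tert-butyldimethylsilyloxy)geranylgeraniol
Product: 6 (2E,6E,10E,14E)-16-(tert-butyldimethylsilyloxy)geranylgeranyl chloride
Conditions: NCS, Me2S, CH2Cl2, -40 to 0 °C; crude chloride used at once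
Reagents that add atoms: N-chlorosuccinimide O=C1CCC(=O)N1Cl
Why: Corey-Kim chlorination proceeds by SN2 attack of chloride on the alkoxysulfonium salt, so the primary allylic chloride should form without allylic transposition or loss of E geometry.

Step 6
Reactants: 6 (2E,6E,10E,14E)-16-(tert-butyldimethylsilyloxy)geranylgeranyl chloride
Product: 7 (2E,6E,10E,14E)-16-(tert-butyldimethylsilyloxy)geranylgeranyl diphosphate
Conditions: (n-Bu4N)3HP2O7 (2 equiv), MeCN, rt; evaporation, tetrabutylammonium salt carried on
Reagents that add atoms: tris(tetrabutylammonium) hydrogen diphosphate CCCC[N+](CCCC)(CCCC)CCCC.CCCC[N+](CCCC)(CCCC)CCCC.CCCC[N+](CCCC)(CCCC)CCCC.OP(=O)([O-])OP(=O)([O-])[O-]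
Why: Davisson-Poulter SN2 displacement of the allylic chloride by the naked diphosphate anion in acetonitrile is the standard entry to prenyl diphosphates.

Step 7
Reactants: 7 (2E,6E,10E,14E)-16-(tert-butyldimethylsilyloxy)geranylgeranyl diphosphate
Product: 8 (2E,6E,10E,14E)-16-hydroxygeranylgeranyl diphosphate
Conditions: TBAF, THF, 0 °C to rt; cation-exchange resin (NH4+ form), then cellulose chromatography (i-PrOH/conc. NH4OH/H2O)
Reagents that add atoms: none
Why: Fluoride desilylation runs under basic aprotic conditions in which an allylic diphosphate anion (which ionises only with acid or metal-ion assistance) should be inert, as in the desilylation of silyl-protected nucleoside polyphosphates.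

Step 8
Reactants: 8 (2E,6E,10E,14E)-16-hydroxygeranylgeranyl diphosphate
Product: 9 ent-8,18-dihydroxycopalyl diphosphate (trans-decalin; C18 hydroxymethyl and 8-OH equatorial; 13E)
Conditions: recombinant class 2 diterpene cyclase variant lacking its catalytic base (copalyl diphosphate synthase family, taken from a screening panel as the one that gives 9), 50 mM HEPES pH 7.5, 0.1 mM MgCl2, 10% glycerol, 5 mM DTT, 30 °C; reversed-phase solid-phase extraction
Reagents that add atoms: water O
Why: Proposed new method: the general acid of the DxDD motif protonates C3 of the chair-chair-folded substrate, C5 adds to C4 and C9 adds to C10 in two anti additions, and because the variant has no base to remove a C17 proton the C8 cation lives long enough to be captured by active-site water; the closest known reaction is the water-terminated bicyclisation of geranylgeranyl diphosphate itself to an 8-hydroxycopalyl diphosphate by such base-deleted class 2 cyclases, and what is new is the allylic hydroxyl on the initiating alkene. Ring A closes 6-endo on the C5-C10 alkene and ring B closes 6-endo on the C8-C9 alkene. C5, C9 and C10 follow from the E geometry of the two inner alkenes in the chair-chair fold (H5 and H9 anti to C20); C4 follows from the E geometry of the terminal alkene, whose hydroxymethyl stays anti to C2 and becomes equatorial C18 while the Z methyl becomes axial C19; C8 follows from anti addition of water, which puts the hydroxyl equatorial and C17 axial; the ent sense comes from the contour of the active site. The step needs ent rather than normal folding, water capture rather than proton loss, and ring closure faster than any side reaction of the beta-hydroxy cation at C4 (hydride shift to an aldehyde); the enzyme pocket secures the first, the missing base the second, and the concerted closure together with the equatorial C18, which cannot reach C10, the third. Because the hydroxyl lowers the basicity of the C3-C4 alkene, a panel of base-deleted class 2 diterpene cyclases would be screened and the best one improved by directed evolution if turnover is low.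

Step 9
Reactants: 9 ent-8,18-dihydroxycopalyl diphosphate
Product: 10 (13E)-ent-labd-13-ene-8,15,18-triol
Conditions: calf intestinal alkaline phosphatase, glycine buffer pH 9, 1 mM MgCl2, 0.1 mM ZnCl2, 37 °C; EtOAc extraction
Reagents that add atoms: none
Why: Enzymatic phosphate hydrolysis cleaves P-O bonds only, so C15-O and the 13E alkene are kept and the acid-induced allylic ionisation (ether formation with the C8 hydroxyl) is avoided.

Step 10
Reactants: 10 (13E)-ent-labd-13-ene-8,15,18-triol
Product: 11 (13S)-ent-labdane-8,15,18-triol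
Conditions: Ru(OAc)2[(R)-BINAP] (1 mol%), H2 (100 atm), MeOH-H2O 95:5, 20 °C
Reagents that add atoms: none
Why: Noyori hydroxyl-directed asymmetric hydrogenation of the E allylic alcohol sets C13 by catalyst control; the (R)-BINAP complex reduces geraniol-type E substrates to the (S)-citronellol-type center, which is (13S) here.

Step 11
Reactants: 11 (13S)-ent-labdane-8,15,18-triol
Product: 12 (13S)-15-(tert-butyldiphenylsilyloxy)-ent-labdane-8,18-diol
Conditions: TBDPSCl (1.05 equiv), imidazole, CH2Cl2, -20 to 0 °C
Reagents that add atoms: tert-butyldiphenylsilyl chloride CC(C)(C)[Si](Cl)(c1ccccc1)c1ccccc1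
Why: Sterically controlled silylation with the bulky chlorosilane should pick the unhindered C15 hydroxyl over the neopentyl C18 hydroxyl and the tertiary C8 hydroxyl.

Step 12
Reactants: 12 (13S)-15-(tert-butyldiphenylsilyloxy)-ent-labdane-8,18-diol; 13 angelic acid
Product: 15 (13S)-18-angeloyloxy-15-(tert-butyldiphenylsilyloxy)-ent-labdan-8-ol, via angelic 2,4,6-trichlorobenzoic anhydride 14 (not isolated)
Conditions: 13, 2,4,6-Cl3C6H2COCl, Et3N, toluene, rt; then 12, 80 °C
Reagents that add atoms: 2,4,6-trichlorobenzoyl chloride O=C(Cl)c1c(Cl)cc(Cl)cc1Cl (its atoms stay only in intermediate 14)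
Why: In this Yamaguchi esterification the C18 hydroxyl attacks the angeloyl carbonyl of 14 (the aroyl carbonyl is shielded by two ortho chlorines), the tertiary C8 hydroxyl is too hindered to react, and leaving out DMAP avoids the addition-elimination that turns an angelate into a tiglate.

Step 13
Reactants: 15 (13S)-18-angeloyloxy-15-(tert-butyldiphenylsilyloxy)-ent-labdan-8-ol
Product: 16 (13S)-18-angeloyloxy-ent-labdane-8,15-diol
Conditions: TBAF, AcOH, THF, rt
Reagents that add atoms: none
Why: Acetic acid-buffered fluoride desilylation frees O15 without hydrolysing or isomerising the angelate.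

Step 14
Reactants: 16 (13S)-18-angeloyloxy-ent-labdane-8,15-diol; 17 Meldrum's acid
Product: 18 (13S)-18-angeloyloxy-8-hydroxy-ent-labdan-15-yl hydrogen malonate (target)
Conditions: 17 (1.2 equiv), toluene, 90 °C
Reagents that add atoms: none
Why: Alcoholysis of Meldrum's acid by the primary C15 hydroxyl opens the ring with loss of acetone and gives the malonic half ester directly, while the tertiary C8 hydroxyl should not react.

**Compound list**

1 | geranylgeraniol | CC(C)=CCC/C(C)=C/CC/C(C)=C/CC/C(C)=C/CO | starting material
2 | geranylgeranyl acetate | CC(C)=CCC/C(C)=C/CC/C(C)=C/CC/C(C)=C/COC(C)=O | intermediate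
3 | (2E,6E,10E,14E)-16-hydroxygeranylgeranyl acetate | OC/C(C)=C/CC/C(C)=C/CC/C(C)=C/CC/C(C)=C/COC(C)=O | intermediate
4 | (2E,6E,10E,14E)-16-(tert-butyldimethylsilyloxy)geranylgeranyl acetate | CC(C)(C)[Si](C)(C)OC/C(C)=C/CC/C(C)=C/CC/C(C)=C/CC/C(C)=C/COC(C)=O | intermediate
5 | (2E,6E,10E,14E)-16-(tert-butyldimethylsilyloxy)geranylgeraniol | CC(C)(C)[Si](C)(C)OC/C(C)=C/CC/C(C)=C/CC/C(C)=C/CC/C(C)=C/CO | intermediate
6 | (2E,6E,10E,14E)-16-(tert-butyldimethylsilyloxy)geranylgeranyl chloride | CC(C)(C)[Si](C)(C)OC/C(C)=C/CC/C(C)=C/CC/C(C)=C/CC/C(C)=C/CCl | intermediate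
7 | (2E,6E,10E,14E)-16-(tert-butyldimethylsilyloxy)geranylgeranyl diphosphate | CC(C)(C)[Si](C)(C)OC/C(C)=C/CC/C(C)=C/CC/C(C)=C/CC/C(C)=C/COP(=O)(O)OP(=O)(O)O | intermediate
8 | (2E,6E,10E,14E)-16-hydroxygeranylgeranyl diphosphate (key-step precursor) | OC/C(C)=C/CC/C(C)=C/CC/C(C)=C/CC/C(C)=C/COP(=O)(O)OP(=O)(O)O | intermediate
9 | ent-8,18-dihydroxycopalyl diphosphate; trans-decalin with axial C20, H5 and H9 on the face opposite C20, equatorial C18 hydroxymethyl, equatorial 8-OH, 13E (key-step product) | OC[C@@]1(C)CCC[C@]2(C)[C@@H]1CC[C@](C)(O)[C@H]2CC/C(C)=C/COP(=O)(O)OP(=O)(O)O | intermediate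
10 | (13E)-ent-labd-13-ene-8,15,18-triol | OC[C@@]1(C)CCC[C@]2(C)[C@@H]1CC[C@](C)(O)[C@H]2CC/C(C)=C/CO | intermediate
11 | (13S)-ent-labdane-8,15,18-triol | OC[C@@]1(C)CCC[C@]2(C)[C@@H]1CC[C@](C)(O)[C@H]2CC[C@H](C)CCO | intermediate
12 | (13S)-15-(tert-butyldiphenylsilyloxy)-ent-labdane-8,18-diol | OC[C@@]1(C)CCC[C@]2(C)[C@@H]1CC[C@](C)(O)[C@H]2CC[C@H](C)CCO[Si](c1ccccc1)(c1ccccc1)C(C)(C)C | intermediate
13 | angelic acid, (Z)-2-methylbut-2-enoic acid | C/C=C(/C)C(=O)O | starting material
14 | angelic 2,4,6-trichlorobenzoic anhydride (formed in the flask) | C/C=C(/C)C(=O)OC(=O)c1c(Cl)cc(Cl)cc1Cl | intermediate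
15 | (13S)-18-angeloyloxy-15-(tert-butyldiphenylsilyloxy)-ent-labdan-8-ol | C/C=C(/C)C(=O)OC[C@@]1(C)CCC[C@]2(C)[C@@H]1CC[C@](C)(O)[C@H]2CC[C@H](C)CCO[Si](c1ccccc1)(c1ccccc1)C(C)(C)C | intermediate
16 | (13S)-18-angeloyloxy-ent-labdane-8,15-diol | C/C=C(/C)C(=O)OC[C@@]1(C)CCC[C@]2(C)[C@@H]1CC[C@](C)(O)[C@H]2CC[C@H](C)CCO | intermediate
17 | Meldrum's acid, 2,2-dimethyl-1,3-dioxane-4,6-dione | CC1(C)OC(=O)CC(=O)O1 | starting material
18 | (13S)-18-angeloyloxy-8-hydroxy-ent-labdan-15-yl hydrogen malonate, CNP0286290.1 | C/C=C(/C)C(=O)OC[C@@]1(C)CCC[C@]2(C)[C@@H]1CC[C@](C)(O)[C@H]2CC[C@H](C)CCOC(=O)CC(=O)O | target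

**Step count and risks**

Total step count: 14. Longest linear sequence: 14 steps, from geranylgeraniol 1 to target 18.

Steps most likely to fail:

1. Step 8 (Proposed new method). The cyclase may not protonate the hydroxyl-deactivated C3-C4 alkene at a useful rate, may stop after ring A, or may end the cascade by proton loss instead of water capture. The fallback is known chemistry, sets out from 3 and comes back at 11.
   - Sharpless asymmetric epoxidation of 3 (Ti(OiPr)4, D-(-)-diethyl tartrate, t-BuOOH, 4 Å molecular sieves, CH2Cl2, -20 °C) should give the (14R,15R)-epoxy alcohol F1.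
   - Silylation (TBSCl, imidazole, DMF) should give the silyl ether F2.
   - MeAlCl2 in CH2Cl2 at -78 °C should open the epoxide at C15 with inversion, in concert with chair-chair closure of ring A and ring B, to give the 3-hydroxy-8(17)-ene F3, purified on AgNO3-impregnated silica. The (14R) epoxide enforces the ent fold and the E-CH2OTBS group again ends equatorial as C18.
   - The extra C3 hydroxyl would be removed by Barton-McCombie deoxygenation: PhOC(S)Cl, pyridine, DMAP to the thionocarbonate F4, then Bu3SnH, AIBN, toluene, 90 °C to the 3-deoxy compound F5.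
   - TBAF in THF followed by K2CO3 in MeOH should free both primary hydroxyls to give the diene diol F6.
   - Ru(OAc)2[(R)-BINAP]/H2 should reduce only the allylic alcohol alkene to the (13S)-ene diol F7.
   - mCPBA/NaHCO3 should epoxidise the exocyclic alkene from the face away from axial C20 to give the spiro-epoxide F8.
   - LiAlH4 in THF should open F8 at C17 to give the equatorial tertiary alcohol 11.

2. Step 12. The angeloyl unit may isomerise from Z to E during activation (tiglate formation), and acylation of the neopentyl C18 hydroxyl may be slow. The fallback builds the Z alkene on the ester instead of transferring it; it sets out from 12 and comes back at 15.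
   - Steglich esterification of 12 with 2-[bis(2,2,2-trifluoroethoxy)phosphoryl]propanoic acid (DCC, DMAP, CH2Cl2) should give the phosphonopropionate F9.
   - Still-Gennari olefination of F9 with acetaldehyde (KHMDS, 18-crown-6, THF, -78 °C) should give the Z-configured 2-methylbut-2-enoate 15.

3. Step 11. Discrimination between the two primary hydroxyls may be incomplete (silylation at C18 or at both positions). The fallback uses enzymatic acyl protection instead of silylation; it sets out from 11 and comes back at 16.
   - Candida antarctica lipase B with vinyl acetate in MTBE at 30 °C should acetylate only the unhindered C15 hydroxyl to give the monoacetate F10.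
   - Yamaguchi acylation of F10 with 13 as in step 12 should give the 15-acetate 18-angelate F11.
   - K2CO3 in MeOH at 0 °C should cleave the primary acetate much faster than the hindered conjugated neopentyl ester and give 16.

**Further compounds**

F1 | step 8 | (2E,6E,10E,14R,15R)-14,15-epoxy-16-hydroxygeranylgeranyl acetate | OC[C@@]1(C)O[C@@H]1CC/C(C)=C/CC/C(C)=C/CC/C(C)=C/COC(C)=O
F2 | step 8 | (2E,6E,10E,14R,15R)-16-(tert-butyldimethylsilyloxy)-14,15-epoxygeranylgeranyl acetate | CC(C)(C)[Si](C)(C)OC[C@@]1(C)O[C@@H]1CC/C(C)=C/CC/C(C)=C/CC/C(C)=C/COC(C)=O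
F3 | step 8 | (13E)-18-(tert-butyldimethylsilyloxy)-3-hydroxy-ent-labda-8(17),13-dien-15-yl acetate (3-OH equatorial) | CC(C)(C)[Si](C)(C)OC[C@@]1(C)[C@H](O)CC[C@]2(C)[C@@H]1CCC(=C)[C@H]2CC/C(C)=C/COC(C)=O
F4 | step 8 | 3-O-(phenoxythiocarbonyl) derivative of F3 | CC(C)(C)[Si](C)(C)OC[C@@]1(C)[C@H](OC(=S)Oc3ccccc3)CC[C@]2(C)[C@@H]1CCC(=C)[C@H]2CC/C(C)=C/COC(C)=O
F5 | step 8 | (13E)-18-(tert-butyldimethylsilyloxy)-ent-labda-8(17),13-dien-15-yl acetate | CC(C)(C)[Si](C)(C)OC[C@@]1(C)CCC[C@]2(C)[C@@H]1CCC(=C)[C@H]2CC/C(C)=C/COC(C)=O
F6 | step 8 | (13E)-ent-labda-8(17),13-diene-15,18-diol | OC[C@@]1(C)CCC[C@]2(C)[C@@H]1CCC(=C)[C@H]2CC/C(C)=C/CO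
F7 | step 8 | (13S)-ent-labd-8(17)-ene-15,18-diol | OC[C@@]1(C)CCC[C@]2(C)[C@@H]1CCC(=C)[C@H]2CC[C@H](C)CCO
F8 | step 8 | (13S)-8,17-epoxy-ent-labdane-15,18-diol (epoxide oxygen equatorial at C8) | OC[C@@]1(C)CCC[C@]2(C)[C@@H]1CC[C@@]3(CO3)[C@H]2CC[C@H](C)CCO
F9 | step 12 | (13S)-15-(tert-butyldiphenylsilyloxy)-8-hydroxy-ent-labdan-18-yl 2-[bis(2,2,2-trifluoroethoxy)phosphoryl]propanoate (both epimers at the phosphonate-bearing carbon) | CC(P(=O)(OCC(F)(F)F)OCC(F)(F)F)C(=O)OC[C@@]1(C)CCC[C@]2(C)[C@@H]1CC[C@](C)(O)[C@H]2CC[C@H](C)CCO[Si](c1ccccc1)(c1ccccc1)C(C)(C)C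
F10 | step 11 | (13S)-8,18-dihydroxy-ent-labdan-15-yl acetate | OC[C@@]1(C)CCC[C@]2(C)[C@@H]1CC[C@](C)(O)[C@H]2CC[C@H](C)CCOC(C)=O
F11 | step 11 | (13S)-18-angeloyloxy-8-hydroxy-ent-labdan-15-yl acetate | C/C=C(/C)C(=O)OC[C@@]1(C)CCC[C@]2(C)[C@@H]1CC[C@](C)(O)[C@H]2CC[C@H](C)CCOC(C)=O
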